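Ring A of the target is a 3-methoxycyclohex-2-enone (C1 ketone, C2=C3–OMe, C4 mixed ketal, C5H2, C6–allyl), the oxidation pattern that a 1,1-dimethoxy-3-silyloxydiene leaves after [4+2] addition and loss of methanol. The route therefore disconnects C5–C6 and C3–C4: a copper–bis(oxazoline)-catalysed Diels–Alder reaction joins (3Z)-1,1-dimethoxy-3-(trimethylsilyloxy)hepta-1,3,6-triene to methyl 2-(2-allyl-4,5-dimethoxyphenoxy)acrylate, building ring A, the aryloxy-bearing quaternary C4 and the C6 stereocentre in one operation. The ester on C4 is a placeholder: saponification and oxidative decarboxylation in methanol exchange it for the C4 methoxy group under the direction of C6.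

Key step: step 6

Remarks on the chemistry (ring A numbering throughout: C1 ketone, C2=C3–OMe, C4 ketal carbon, C5H2, C6 allyl-bearing carbon):
- The target is (4R,6S): the C4 aryloxy group and the C6 allyl group are cis, and the C4 methoxy group is trans to the allyl group.
- No skeletal error was found. The cycloadduct is planned as the (1S,5S) ester (CO2Me cis to allyl), which is the endo product. Its C4 configuration is erased later, so only C6 has to be carried through.
- The sense of induction of the copper complex on this five-membered chelate cannot be predicted with certainty. It is to be established on the first run, the two enantiomers of the ligand being equally available.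
- Design choices: the dienol ether is made under conditions expected to favour the (3Z) geometry, since only that isomer reaches the s-cis conformation. The hexafluoroantimonate copper complex is chosen over the triflate because the aryl vinyl ether oxygen is a weak donor.
- t-Bu-box = 2,2'-(propane-2,2-diyl)bis(4-tert-butyl-4,5-dihydro-1,3-oxazole); the complex is made from CuCl2, the ligand and AgSbF6.

Step 1
Reactants: 1 3,4-dimethoxyphenol; 2 allyl bromide
Product: 3 4-(allyloxy)-1,2-dimethoxybenzene
Conditions: K2CO3, acetone, reflux
Reagents that add atoms: none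
Why: Williamson ether synthesis in which the phenoxide formed with K2CO3 displaces bromide from the primary allylic halide (SN2) at oxygen, with no stereocentre involved.

Step 2
Reactants: 3 4-(allyloxy)-1,2-dimethoxybenzene
Product: 5 2-allyl-4,5-dimethoxyphenol, via 6-allyl-3,4-dimethoxycyclohexa-2,4-dien-1-one 4 (not isolated)
Conditions: N,N-diethylaniline, 190 °C, argon
Reagents that add atoms: none
Why: Aromatic Claisen rearrangement in which the [3,3]-sigmatropic shift delivers the allyl group to the unflanked ortho carbon to give dienone 4, which tautomerises to the phenol, the minor isomer from migration to the flanked ortho carbon being removed by chromatography.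

Step 3
Reactants: 5 2-allyl-4,5-dimethoxyphenol; 6 methyl 2,3-dibromopropanoate
Product: 10 methyl 2-(2-allyl-4,5-dimethoxyphenoxy)acrylate, via methyl 2-bromoacrylate 7 (not isolated), via the 3-aryloxy-2-bromopropanoate 8 (not isolated), via the 2,3-bis(aryloxy)propanoate 9 (not isolated)
Conditions: K2CO3 (3 equiv), acetone, reflux
Reagents that add atoms: none
Why: Elimination–addition–substitution–elimination cascade in which K2CO3 dehydrobrominates 6 to 7, the phenoxide of 5 adds to its CH2 terminus (oxa-Michael addition) to give 8, a second phenoxide displaces the activated α-bromide (SN2) to give 9, and E1cB loss of the β-aryloxide returns one phenoxide and leaves the 2-aryloxyacrylate, which has no stereocentre.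

Step 4
Reactants: 11 pent-4-enoyl chloride; 12 1,1-dimethoxyethene
Product: 13 1,1-dimethoxyhepta-1,6-dien-3-one
Conditions: Et3N, Et2O, 0 °C → rt (11 added slowly to excess 12)
Reagents that add atoms: none
Why: C-Acylation of a ketene acetal in which the nucleophilic CH2 terminus of 12 attacks the acid chloride and Et3N takes up the HCl to give the β-acyl ketene acetal, slow addition of 11 keeping ketene formation in check.

Step 5
Reactants: 13 1,1-dimethoxyhepta-1,6-dien-3-one
Product: 15 (3Z)-1,1-dimethoxy-3-(trimethylsilyloxy)hepta-1,3,6-triene, via the lithium dienolate 14 (not isolated)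
Conditions: LDA, THF/DMPU, −78 °C; then TMSCl, −78 → 0 °C; non-aqueous work-up, used at once
Reagents that add atoms: chlorotrimethylsilane, C[Si](C)(C)Cl
Why: Enolate O-silylation in which the C4 methylene is the only enolisable position of 13 and deprotonation by LDA in the presence of the strongly coordinating cosolvent followed by trapping on oxygen should favour the (Z)-enol ether, whose allylic CH2 lies trans to C2 so that the diene can reach its s-cis conformation.

Step 6
Reactants: 10 methyl 2-(2-allyl-4,5-dimethoxyphenoxy)acrylate; 15 (3Z)-1,1-dimethoxy-3-(trimethylsilyloxy)hepta-1,3,6-triene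
Product: 17 methyl (1S,5S)-5-allyl-1-(2-allyl-4,5-dimethoxyphenoxy)-2-methoxy-4-oxocyclohex-2-ene-1-carboxylate, via the silyl enol ether ketal cycloadduct 16 (not isolated)
Conditions: [Cu(t-Bu-box)](SbF6)2 (10 mol %; ligand enantiomer chosen for the (1S,5S) cycloadduct), 4 Å MS, CH2Cl2, −78 → −40 °C; then 1 M HCl, THF, 0 °C
Reagents that add atoms: none
Why: Proposed new method: the dicationic copper complex should bind 10 through its ester carbonyl and aryloxy oxygen in a five-membered chelate, so that the allyl-bearing terminus of 15 (future C6) adds to the acrylate CH2 (future C5) and the α-carbon (future C4) closes onto the dimethoxy-substituted terminus (future C3) in a concerted but asynchronous [4+2] addition whose stepwise limit is a Mukaiyama–Michael addition followed by ring closure of the copper enolate, after which dilute HCl cleaves the silyl enol ether of 16 and eliminates one methanol to leave the C1 ketone and the C2=C3–OMe unit. The closest known reaction types are the thermal and Lewis-acid-promoted Diels–Alder reactions of 1,1-dialkoxy-3-silyloxydienes with acrylates and the copper–bis(oxazoline)-catalysed enantioselective cycloadditions and sigmatropic rearrangements of acrylates that carry a 2-thio or 2-alkoxy donor and chelate in the same five-membered mode, whereas their combination on a 2-aryloxyacrylate is untested. Ring A is closed as a six-membered carbocycle by suprafacial [4+2] addition, which in the stepwise limit is a 6-(enolexo)-exo-trig closure. The quaternary centre C4 is controlled by the ligand, whose tert-butyl groups together with the aryl group turned away from them leave one face of the chelated alkene open, and C6 is set relative to C4 by the endo position of the copper-bound ester under the diene combined with the outward (Z) placement of the allylic CH2 substituent of 15, which puts CO2Me and allyl cis. The step needs regio-, endo- and enantioface selectivity: the first follows from the matched push–pull polarisation of diene and dienophile, the other two from the rigid chelate, and a minor C6 epimer is a diastereomer that is removed by chromatography before C4 is erased.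

Step 7
Reactants: 17 methyl (1S,5S)-5-allyl-1-(2-allyl-4,5-dimethoxyphenoxy)-2-methoxy-4-oxocyclohex-2-ene-1-carboxylate
Product: 19 (1S,5S)-5-allyl-1-(2-allyl-4,5-dimethoxyphenoxy)-2-methoxy-4-oxocyclohex-2-ene-1-carboxylic acid, via the lithium carboxylate 18 (not isolated)
Conditions: LiOH·H2O, THF/H2O, 0 °C; then cold 0.5 M HCl to pH 3, extracted and used at once
Reagents that add atoms: lithium hydroxide, [Li+].[OH-]
Why: Saponification (BAc2) in which hydroxide attacks the ester carbonyl, activated by the α-aryloxy group, faster than the vinylogous ester at 0 °C, the quaternary C4 cannot epimerise and any epimerisation at C6 would show as a separable diastereomer while C4 is still in place, and the acid, a vinylogous β-keto acid, is kept cold to avoid thermal loss of CO2.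

Step 8
Reactants: 19 (1S,5S)-5-allyl-1-(2-allyl-4,5-dimethoxyphenoxy)-2-methoxy-4-oxocyclohex-2-ene-1-carboxylic acid
Product: 21 (4R,6S)-6-allyl-4-(2-allyl-4,5-dimethoxyphenoxy)-3,4-dimethoxycyclohex-2-en-1-one (the target), via the C4 aryloxycarbenium ion 20 (not isolated)
Conditions: Pb(OAc)4, pyridine, MeOH/CH2Cl2, −20 → 0 °C
Reagents that add atoms: methanol, CO
Why: Lead tetraacetate oxidative decarboxylation of an α-oxygenated acid with solvent capture, in which ligand exchange at tetravalent lead and loss of CO2 and Pb(OAc)2 give the aryloxy-stabilised cation 20 and methanol adds to C4 along the pseudo-axial trajectory anti to the pseudo-axial C5–H of the half-chair that carries the C6 allyl group pseudo-equatorially (the torsional control known from trans-selective additions to 5-substituted cyclohex-2-enones), so that the methoxy group should enter trans to the allyl group and C4 becomes R, while pyridine buffers the acetic acid that would otherwise ionise the ketal.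

Compound list
1 | 3,4-dimethoxyphenol | COc1ccc(O)cc1OC | starting material
2 | allyl bromide (3-bromoprop-1-ene) | C=CCBr | starting material
3 | 4-(allyloxy)-1,2-dimethoxybenzene | C=CCOc1ccc(OC)c(OC)c1 | intermediate
4 | 6-allyl-3,4-dimethoxycyclohexa-2,4-dien-1-one (racemic, not isolated) | C=CCC1C=C(OC)C(OC)=CC1=O | intermediate
5 | 2-allyl-4,5-dimethoxyphenol | C=CCc1cc(OC)c(OC)cc1O | intermediate
6 | methyl 2,3-dibromopropanoate (racemic) | COC(=O)C(Br)CBr | starting material
7 | methyl 2-bromoacrylate (not isolated) | C=C(Br)C(=O)OC | intermediate
8 | methyl 3-(2-allyl-4,5-dimethoxyphenoxy)-2-bromopropanoate (racemic, not isolated) | C=CCc1cc(OC)c(OC)cc1OCC(Br)C(=O)OC | intermediate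
9 | methyl 2,3-bis(2-allyl-4,5-dimethoxyphenoxy)propanoate (racemic, not isolated) | C=CCc1cc(OC)c(OC)cc1OCC(Oc1cc(OC)c(OC)cc1CC=C)C(=O)OC | intermediate
10 | methyl 2-(2-allyl-4,5-dimethoxyphenoxy)acrylate | C=C(Oc1cc(OC)c(OC)cc1CC=C)C(=O)OC | intermediate
11 | pent-4-enoyl chloride | C=CCCC(=O)Cl | starting material
12 | 1,1-dimethoxyethene | C=C(OC)OC | starting material
13 | 1,1-dimethoxyhepta-1,6-dien-3-one | C=CCCC(=O)C=C(OC)OC | intermediate
14 | lithium (3Z)-1,1-dimethoxyhepta-1,3,6-trien-3-olate (not isolated) | C=CC/C=C([O-])/C=C(OC)OC.[Li+] | intermediate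
15 | (3Z)-1,1-dimethoxy-3-(trimethylsilyloxy)hepta-1,3,6-triene | C=CC/C=C(O[Si](C)(C)C)/C=C(OC)OC | intermediate
16 | methyl (1S,5S)-5-allyl-1-(2-allyl-4,5-dimethoxyphenoxy)-2,2-dimethoxy-4-(trimethylsilyloxy)cyclohex-3-ene-1-carboxylate (not isolated) | C=CC[C@H]1C[C@@](Oc2cc(OC)c(OC)cc2CC=C)(C(=O)OC)C(OC)(OC)C=C1O[Si](C)(C)C | intermediate
17 | methyl (1S,5S)-5-allyl-1-(2-allyl-4,5-dimethoxyphenoxy)-2-methoxy-4-oxocyclohex-2-ene-1-carboxylate | C=CCc1cc(OC)c(OC)cc1O[C@@]1(C(=O)OC)C[C@H](CC=C)C(=O)C=C1OC | intermediate
18 | lithium (1S,5S)-5-allyl-1-(2-allyl-4,5-dimethoxyphenoxy)-2-methoxy-4-oxocyclohex-2-ene-1-carboxylate (not isolated) | C=CCc1cc(OC)c(OC)cc1O[C@@]1(C(=O)[O-])C[C@H](CC=C)C(=O)C=C1OC.[Li+] | intermediate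
19 | (1S,5S)-5-allyl-1-(2-allyl-4,5-dimethoxyphenoxy)-2-methoxy-4-oxocyclohex-2-ene-1-carboxylic acid | C=CCc1cc(OC)c(OC)cc1O[C@@]1(C(=O)O)C[C@H](CC=C)C(=O)C=C1OC | intermediate
20 | [(5S)-5-allyl-2-methoxy-4-oxocyclohex-2-en-1-ylidene](2-allyl-4,5-dimethoxyphenyl)oxonium (not isolated) | C=CCc1cc(OC)c(OC)cc1[O+]=C1C[C@H](CC=C)C(=O)C=C1OC | intermediate
21 | (4R,6S)-6-allyl-4-(2-allyl-4,5-dimethoxyphenoxy)-3,4-dimethoxycyclohex-2-en-1-one (CNP0352100.2) | C=CCc1cc(OC)c(OC)cc1O[C@]1(OC)C[C@H](CC=C)C(=O)C=C1OC | target

Total step count: 8. Longest linear sequence: 6 steps (steps 1, 2, 3, 6, 7, 8); the diene branch (steps 4 and 5) joins at step 6.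

Steps most likely to fail

1. Step 6 (bears the new-method label). The aryloxy oxygen may chelate too weakly, so that one-point binding gives poor facial or endo selectivity. The Lewis acid may also consume the ketene-acetal diene by silyl transfer or by oxidation at divalent copper before cycloaddition, or the stepwise path may stop at the open-chain Michael stage. Fallback with known chemistry, setting out from 10 and 15: the cycloaddition is run thermally without catalyst (toluene, 80–100 °C, sealed tube), the established reactivity mode of 1,1-dialkoxy-3-silyloxydienes with acrylate-type dienophiles. This should give cycloadduct 16 as a racemate, that is, together with its enantiomer methyl (1R,5R)-5-allyl-1-(2-allyl-4,5-dimethoxyphenoxy)-2,2-dimethoxy-4-(trimethylsilyloxy)cyclohex-3-ene-1-carboxylate F1. The same HCl work-up should give the racemic enone ester, 17 together with its enantiomer methyl (1R,5R)-5-allyl-1-(2-allyl-4,5-dimethoxyphenoxy)-2-methoxy-4-oxocyclohex-2-ene-1-carboxylate F2. After chromatographic removal of the C6-epimeric pair, the enantiomers are separated by preparative HPLC on a polysaccharide chiral stationary phase, and the route is rejoined at 17.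

2. Step 8. Cation 20 may lose the C5 proton and aromatise instead of being captured, methanol capture in a protic medium at 0 °C may show poor facial selectivity, or the product ketal may re-ionise and epimerise. Fallback, setting out from 19: the decarboxylation is run in an aprotic medium (Pb(OAc)4, pyridine, benzene, rt), where acetate is the only nucleophile, to give the acylal (5S)-5-allyl-1-(2-allyl-4,5-dimethoxyphenoxy)-2-methoxy-4-oxocyclohex-2-en-1-yl acetate F3 as a mixture of C1 epimers. F3 is then ionised at −78 °C with catalytic TMSOTf in CH2Cl2 in the presence of methoxytrimethylsilane. The stereo-determining C–O bond formation thus takes place at low temperature in a non-protic medium, as in the substitution of an anomeric acetate, and the route is rejoined at 21.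

3. Step 3. The one-pot cascade may stall at the bis(aryloxy) ester, or the bromoacrylate formed in the flask may polymerise before the phenoxide adds. Fallback, setting out from 5: O-alkylation with methyl bromoacetate (K2CO3, acetone) gives methyl 2-(2-allyl-4,5-dimethoxyphenoxy)acetate F4. Its lithium enolate (LiHMDS, THF, −78 °C) is aminomethylated with dimethylmethyleneiminium iodide (Mannich reaction) to give methyl 2-(2-allyl-4,5-dimethoxyphenoxy)-3-(dimethylamino)propanoate F5. Quaternisation with MeI gives 2-(2-allyl-4,5-dimethoxyphenoxy)-3-methoxy-N,N,N-trimethyl-3-oxopropan-1-aminium iodide F6, and DBU-induced elimination of trimethylamine rejoins the route at 10.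

Further compounds
F1 | step 6 | methyl (1R,5R)-5-allyl-1-(2-allyl-4,5-dimethoxyphenoxy)-2,2-dimethoxy-4-(trimethylsilyloxy)cyclohex-3-ene-1-carboxylate | C=CC[C@@H]1C[C@](Oc2cc(OC)c(OC)cc2CC=C)(C(=O)OC)C(OC)(OC)C=C1O[Si](C)(C)C
F2 | step 6 | methyl (1R,5R)-5-allyl-1-(2-allyl-4,5-dimethoxyphenoxy)-2-methoxy-4-oxocyclohex-2-ene-1-carboxylate | C=CCc1cc(OC)c(OC)cc1O[C@]1(C(=O)OC)C[C@@H](CC=C)C(=O)C=C1OC
F3 | step 8 | (5S)-5-allyl-1-(2-allyl-4,5-dimethoxyphenoxy)-2-methoxy-4-oxocyclohex-2-en-1-yl acetate (C1 epimers) | C=CCc1cc(OC)c(OC)cc1OC1(OC(C)=O)C[C@H](CC=C)C(=O)C=C1OC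
F4 | step 3 | methyl 2-(2-allyl-4,5-dimethoxyphenoxy)acetate | C=CCc1cc(OC)c(OC)cc1OCC(=O)OC
F5 | step 3 | methyl 2-(2-allyl-4,5-dimethoxyphenoxy)-3-(dimethylamino)propanoate (racemic) | C=CCc1cc(OC)c(OC)cc1OC(CN(C)C)C(=O)OC
F6 | step 3 | 2-(2-allyl-4,5-dimethoxyphenoxy)-3-methoxy-N,N,N-trimethyl-3-oxopropan-1-aminium iodide (racemic) | C=CCc1cc(OC)c(OC)cc1OC(C[N+](C)(C)C)C(=O)OC.[I-]
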